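**Plan**
- Retrosynthesis: the MOM ether on O5 comes off last. Ring B is cut at C1'–C2' and contracted to a 4-hydroxy-3-methoxycyclobutenone (C2'–C5') carrying a two-carbon bridge (C6', C1') on chromone C2.
- The bridge is cut at the carbinol–alkyne bond (acetylide plus 3-methoxycyclobutenedione) and at its terminal carbon (aldehyde homologation). The pyranone is cut at O1–C2 and C2–C3 (oxalate Claisen), the prenyl group at C3–CH2 (enolate alkylation).
- Forward: ring A is bought as the acetophenone, ring C closes in step 3, the four-membered ring is attached in step 9, and ring B arises last by thermal ring expansion in step 11.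
- The bridge goes through the ring expansion as a cis-alkene, not as the alkyne. A conjugating chromonyl group on an alkyne terminus is expected to steer the enynyl-ketene diradical mainly to five-membered closure, whereas the dienylketene can only close by 6π electrocyclisation and gives the hydroquinone directly.
- Stereochemistry: the target has no stereogenic element. The carbinol centre and alkene geometry of the precursor are consumed in the key step.

Key step: step 11

Remark: artoindonesianin Q is achiral, so the requirement of a single stereoisomer is met by the compound itself; intermediates with a carbinol or sp3 CH centre are racemic.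
Remark: LDA, LiHMDS, LiAlH(OtBu)3, Dess–Martin periodinane and the Ohira–Bestmann reagent are used as purchased reagents.

**Step 1**
Reactants: 1 2',6'-dihydroxy-4'-methoxyacetophenone
Product: 2 1-[4-methoxy-2,6-bis(methoxymethoxy)phenyl]ethan-1-one
Conditions: NaH (2.2 equiv), MOMCl (2.4 equiv), DMF, 0 °C → rt
Reagents that add atoms: chloromethyl methyl ether (MOMCl), COCCl
Why: Williamson-type O-alkylation of both phenoxides; full deprotonation with NaH overcomes the hydrogen bond of the phenols to the ketone.

**Step 2**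
Reactants: 2 1-[4-methoxy-2,6-bis(methoxymethoxy)phenyl]ethan-1-one; 3 prenyl bromide (1-bromo-3-methylbut-2-ene)
Product: 5 1-[4-methoxy-2,6-bis(methoxymethoxy)phenyl]-5-methylhex-4-en-1-one, via lithium enolate 4 (not isolated)
Conditions: LDA (1.05 equiv), THF, −78 °C; then 3, −78 → −20 °C
Reagents that add atoms: none
Why: Kinetic lithium enolate formation at the methyl group followed by SN2 alkylation at the primary carbon of the allylic bromide; low temperature and the absence of excess base should limit proton exchange and double alkylation.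

**Step 3**
Reactants: 5 1-[4-methoxy-2,6-bis(methoxymethoxy)phenyl]-5-methylhex-4-en-1-one; 6 diethyl oxalate
Product: 8 ethyl 5-hydroxy-7-methoxy-3-(3-methylbut-2-en-1-yl)-4-oxo-4H-chromene-2-carboxylate, via diketo ester 7 (not isolated)
Conditions: NaOEt (3 equiv), EtOH, 60 °C; then 3 M aq. HCl, 60 °C
Reagents that add atoms: none
Why: Crossed Claisen condensation of the ketone α-methylene with non-enolisable diethyl oxalate, driven by deprotonation of the 2,4-dioxo ester, followed by acid cleavage of both MOM ethers and cyclodehydration of either of the two equivalent phenols onto the α-keto ester carbonyl (Kostanecki-type chromone-2-carboxylate synthesis), which leaves the other phenol as the chelated 5-OH.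

**Step 4**
Reactants: 8 ethyl 5-hydroxy-7-methoxy-3-(3-methylbut-2-en-1-yl)-4-oxo-4H-chromene-2-carboxylate
Product: 9 ethyl 7-methoxy-5-(methoxymethoxy)-3-(3-methylbut-2-en-1-yl)-4-oxo-4H-chromene-2-carboxylate
Conditions: NaH (1.2 equiv), MOMCl (1.3 equiv), DMF, 0 °C → rt
Reagents that add atoms: chloromethyl methyl ether (MOMCl), COCCl
Why: O-alkylation of the sodium 5-phenoxide, the only acidic site, masks the phenol for the later strong-base step.

**Step 5**
Reactants: 9 ethyl 7-methoxy-5-(methoxymethoxy)-3-(3-methylbut-2-en-1-yl)-4-oxo-4H-chromene-2-carboxylate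
Product: 10 2-(hydroxymethyl)-7-methoxy-5-(methoxymethoxy)-3-(3-methylbut-2-en-1-yl)-4H-chromen-4-one
Conditions: NaBH4, EtOH–THF, 0 °C
Reagents that add atoms: none
Why: Chemoselective borohydride reduction of the activated ester on the electron-poor pyranone carbon, a known behaviour of chromone-2-carboxylates, while the vinylogous-ester carbonyl C4 is left alone.

**Step 6**
Reactants: 10 2-(hydroxymethyl)-7-methoxy-5-(methoxymethoxy)-3-(3-methylbut-2-en-1-yl)-4H-chromen-4-one
Product: 11 7-methoxy-5-(methoxymethoxy)-3-(3-methylbut-2-en-1-yl)-4-oxo-4H-chromene-2-carbaldehyde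
Conditions: Dess–Martin periodinane, CH2Cl2, 0 °C → rt
Reagents that add atoms: none
Why: Dess–Martin oxidation of the primary allylic-type alcohol stops at the aldehyde and tolerates the prenyl olefin and the MOM ether.

**Step 7**
Reactants: 11 7-methoxy-5-(methoxymethoxy)-3-(3-methylbut-2-en-1-yl)-4-oxo-4H-chromene-2-carbaldehyde
Product: 12 2-ethynyl-7-methoxy-5-(methoxymethoxy)-3-(3-methylbut-2-en-1-yl)-4H-chromen-4-one
Conditions: Ohira–Bestmann reagent, K2CO3, MeOH, 0 °C → rt
Reagents that add atoms: dimethyl (1-diazo-2-oxopropyl)phosphonate (Ohira–Bestmann reagent), CC(=O)C(=[N+]=[N-])P(=O)(OC)OC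
Why: Seyferth–Gilbert homologation in the Ohira–Bestmann form: the diazomethylphosphonate anion released by methanolysis adds to the non-enolisable aldehyde, and loss of phosphate and N2 with 1,2-hydrogen shift gives the terminal alkyne under mild carbonate conditions.

**Step 8**
Reactants: 13 dimethyl squarate (3,4-dimethoxycyclobut-3-ene-1,2-dione)
Product: 15 3-methoxycyclobut-3-ene-1,2-dione (methyl semisquarate), via hydroxycyclobutenone 14 (not isolated)
Conditions: LiAlH(OtBu)3 (1.05 equiv), THF, −78 °C; then 6 M aq. HCl, CH2Cl2, 0 °C → rt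
Reagents that add atoms: water (supplies the new carbonyl oxygen), O
Why: Mono-1,2-reduction of one squarate carbonyl with a hindered hydride, then acid-induced ionisation of the carbinol to a methoxy-stabilised cyclobutenyl cation, hydration and loss of methanol, the known route from dialkyl squarates to 4-substituted (here 4-H) 3-alkoxycyclobutenediones.

**Step 9**
Reactants: 12 2-ethynyl-7-methoxy-5-(methoxymethoxy)-3-(3-methylbut-2-en-1-yl)-4H-chromen-4-one; 15 3-methoxycyclobut-3-ene-1,2-dione
Product: 17 4-hydroxy-3-methoxy-4-{[7-methoxy-5-(methoxymethoxy)-3-(3-methylbut-2-en-1-yl)-4-oxo-4H-chromen-2-yl]ethynyl}cyclobut-2-en-1-one (racemic), via lithium acetylide 16 (not isolated)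
Conditions: LiHMDS (1.05 equiv), THF, −78 °C, 10 min; cannulated into 15 (1.3 equiv), THF, −78 °C; sat. NH4Cl at −78 °C
Reagents that add atoms: none
Why: 1,2-Addition of a lithium acetylide to the more electrophilic carbonyl of the 3-alkoxycyclobutenedione (the one next to the methoxy-bearing carbon, not part of the vinylogous ester), the known regiochemistry of organolithium additions to semisquarates; the non-nucleophilic amide base and inverse addition at −78 °C treat the electron-poor acetylide like a lithium propiolate.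

**Step 10**
Reactants: 17 4-hydroxy-3-methoxy-4-{[7-methoxy-5-(methoxymethoxy)-3-(3-methylbut-2-en-1-yl)-4-oxo-4H-chromen-2-yl]ethynyl}cyclobut-2-en-1-one
Product: 18 4-hydroxy-3-methoxy-4-{(Z)-2-[7-methoxy-5-(methoxymethoxy)-3-(3-methylbut-2-en-1-yl)-4-oxo-4H-chromen-2-yl]ethenyl}cyclobut-2-en-1-one (racemic)
Conditions: H2 (1 atm), Lindlar catalyst (Pd/CaCO3, Pb-poisoned), quinoline, EtOAc, rt, stopped after 1 equiv H2
Reagents that add atoms: none
Why: Lindlar syn-semi-hydrogenation of the disubstituted alkyne should stop at the (Z)-alkene, because the trisubstituted prenyl olefin, the tetrasubstituted chromone C2=C3 and the β-methoxy enone of the four-membered ring are too hindered or too electron-rich to compete on the poisoned catalyst.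

**Step 11**
Reactants: 18 4-hydroxy-3-methoxy-4-{(Z)-2-[7-methoxy-5-(methoxymethoxy)-3-(3-methylbut-2-en-1-yl)-4-oxo-4H-chromen-2-yl]ethenyl}cyclobut-2-en-1-one
Product: 21 2-(2,5-dihydroxy-4-methoxyphenyl)-7-methoxy-5-(methoxymethoxy)-3-(3-methylbut-2-en-1-yl)-4H-chromen-4-one, via dienylketene 19 (not isolated), via cyclohexadienone 20 (not isolated)
Conditions: degassed toluene (0.01 M), 110 °C, Ar
Reagents that add atoms: none
Why: Heating triggers the thermally allowed conrotatory 4π ring opening of the cyclobutenone (C1–C4 bond), and the C4 hydroxyl, being the stronger π-donor, rotates outward, so that the alkenyl arm ends up cis to the ketene in dienylketene 19. Disrotatory 6π electrocyclisation of the ketene C=C with the two following double bonds then joins the ketene carbon (future C2') to the distal alkene carbon (future C1'), closing the six-membered B ring as cyclohexa-2,4-dienone 20, and enolisation of 20 aromatises it to the hydroquinone. The closest known reaction is the thermal ring expansion of 4-alkenyl- and 4-aryl-4-hydroxycyclobutenones to hydroquinones, the closed-shell relative of the Moore rearrangement of 4-alkynyl analogues. No stereocentre is created, since the carbinol carbon and the transient sp3 carbon of 20 both become aromatic carbons and the alkene geometry is lost. The step needs outward rotation of the hydroxyl and six- rather than five-membered closure: the first is secured by the donor hydroxyl on C4, the second by working at the alkene oxidation level, where no diradical is formed that could close to an alkylidenecyclopentenedione or abstract an allylic hydrogen from the prenyl group. The positions of the substituents (methoxy at C4', oxygens at C2' and C5', chromone at C1') follow from the substitution of the four-membered ring and need no control.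

**Step 12**
Reactants: 21 2-(2,5-dihydroxy-4-methoxyphenyl)-7-methoxy-5-(methoxymethoxy)-3-(3-methylbut-2-en-1-yl)-4H-chromen-4-one
Product: 22 artoindonesianin Q, 2-(2,5-dihydroxy-4-methoxyphenyl)-5-hydroxy-7-methoxy-3-(3-methylbut-2-en-1-yl)-4H-chromen-4-one
Conditions: 3 M aq. HCl, THF, 45 °C, Ar
Reagents that add atoms: none
Why: Acid-catalysed hydrolysis of the MOM acetal frees the 5-OH; the prenyl group has no phenol within reach for a five- or six-membered cyclisation (closure onto the 2'-OH would need an eight-membered ring), so it should survive the mild acid.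

**Compound list**
1 | 2',6'-dihydroxy-4'-methoxyacetophenone | CC(=O)c1c(O)cc(OC)cc1O | starting material
2 | 1-[4-methoxy-2,6-bis(methoxymethoxy)phenyl]ethan-1-one | CC(=O)c1c(OCOC)cc(OC)cc1OCOC | intermediate
3 | prenyl bromide (1-bromo-3-methylbut-2-ene) | CC(C)=CCBr | starting material
4 | lithium 1-[4-methoxy-2,6-bis(methoxymethoxy)phenyl]ethen-1-olate (lithium enolate of 2, not isolated) | [Li]OC(=C)c1c(OCOC)cc(OC)cc1OCOC | intermediate
5 | 1-[4-methoxy-2,6-bis(methoxymethoxy)phenyl]-5-methylhex-4-en-1-one | CC(C)=CCCC(=O)c1c(OCOC)cc(OC)cc1OCOC | intermediate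
6 | diethyl oxalate | CCOC(=O)C(=O)OCC | starting material
7 | ethyl 3-[4-methoxy-2,6-bis(methoxymethoxy)benzoyl]-6-methyl-2-oxohept-5-enoate (racemic, not isolated) | CCOC(=O)C(=O)C(CC=C(C)C)C(=O)c1c(OCOC)cc(OC)cc1OCOC | intermediate
8 | ethyl 5-hydroxy-7-methoxy-3-(3-methylbut-2-en-1-yl)-4-oxo-4H-chromene-2-carboxylate | CCOC(=O)c1oc2cc(OC)cc(O)c2c(=O)c1CC=C(C)C | intermediate
9 | ethyl 7-methoxy-5-(methoxymethoxy)-3-(3-methylbut-2-en-1-yl)-4-oxo-4H-chromene-2-carboxylate | CCOC(=O)c1oc2cc(OC)cc(OCOC)c2c(=O)c1CC=C(C)C | intermediate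
10 | 2-(hydroxymethyl)-7-methoxy-5-(methoxymethoxy)-3-(3-methylbut-2-en-1-yl)-4H-chromen-4-one | OCc1oc2cc(OC)cc(OCOC)c2c(=O)c1CC=C(C)C | intermediate
11 | 7-methoxy-5-(methoxymethoxy)-3-(3-methylbut-2-en-1-yl)-4-oxo-4H-chromene-2-carbaldehyde | O=Cc1oc2cc(OC)cc(OCOC)c2c(=O)c1CC=C(C)C | intermediate
12 | 2-ethynyl-7-methoxy-5-(methoxymethoxy)-3-(3-methylbut-2-en-1-yl)-4H-chromen-4-one | C#Cc1oc2cc(OC)cc(OCOC)c2c(=O)c1CC=C(C)C | intermediate
13 | dimethyl squarate (3,4-dimethoxycyclobut-3-ene-1,2-dione) | COC1=C(OC)C(=O)C1=O | starting material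
14 | 4-hydroxy-2,3-dimethoxycyclobut-2-en-1-one (racemic, not isolated) | COC1=C(OC)C(=O)C1O | intermediate
15 | 3-methoxycyclobut-3-ene-1,2-dione (methyl semisquarate) | COC1=CC(=O)C1=O | intermediate
16 | lithium acetylide of 12 (not isolated) | [Li]C#Cc1oc2cc(OC)cc(OCOC)c2c(=O)c1CC=C(C)C | intermediate
17 | 4-hydroxy-3-methoxy-4-{[7-methoxy-5-(methoxymethoxy)-3-(3-methylbut-2-en-1-yl)-4-oxo-4H-chromen-2-yl]ethynyl}cyclobut-2-en-1-one (racemic) | COC1=CC(=O)C1(O)C#Cc1oc2cc(OC)cc(OCOC)c2c(=O)c1CC=C(C)C | intermediate
18 | 4-hydroxy-3-methoxy-4-{(Z)-2-[7-methoxy-5-(methoxymethoxy)-3-(3-methylbut-2-en-1-yl)-4-oxo-4H-chromen-2-yl]ethenyl}cyclobut-2-en-1-one (racemic) | COC1=CC(=O)C1(O)/C=C\c1oc2cc(OC)cc(OCOC)c2c(=O)c1CC=C(C)C | intermediate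
19 | (3Z,5Z)-4-hydroxy-3-methoxy-6-[7-methoxy-5-(methoxymethoxy)-3-(3-methylbut-2-en-1-yl)-4-oxo-4H-chromen-2-yl]hexa-1,3,5-trien-1-one (dienylketene, not isolated) | O=C=C/C(OC)=C(\C=C/c1oc2cc(OC)cc(OCOC)c2c(=O)c1CC=C(C)C)O | intermediate
20 | 4-hydroxy-3-methoxy-6-[7-methoxy-5-(methoxymethoxy)-3-(3-methylbut-2-en-1-yl)-4-oxo-4H-chromen-2-yl]cyclohexa-2,4-dien-1-one (racemic, not isolated) | COC1=CC(=O)C(c2oc3cc(OC)cc(OCOC)c3c(=O)c2CC=C(C)C)C=C1O | intermediate
21 | 2-(2,5-dihydroxy-4-methoxyphenyl)-7-methoxy-5-(methoxymethoxy)-3-(3-methylbut-2-en-1-yl)-4H-chromen-4-one | COc1cc(OCOC)c2c(=O)c(CC=C(C)C)c(-c3cc(O)c(OC)cc3O)oc2c1 | intermediate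
22 | artoindonesianin Q, 2-(2,5-dihydroxy-4-methoxyphenyl)-5-hydroxy-7-methoxy-3-(3-methylbut-2-en-1-yl)-4H-chromen-4-one | COc1cc(O)c2c(=O)c(CC=C(C)C)c(-c3cc(O)c(OC)cc3O)oc2c1 | target

**Step count and risks**
Total step count: 12. Longest linear sequence: 11 (steps 1–7 and 9–12); step 8 is a one-step side branch.

Step 9 is the most likely to fail. The lithiated enyne may attack the chromone carbonyl or C2 of a second molecule before it reaches the dione, or add to the dione without clean 1,2-selectivity. The fallback sets out from 12 and returns at 17, and makes the bond by fluoride-triggered alkynyl transfer from silicon so that no acetylide accumulates. LiHMDS is added to a mixture of 12 and Me3SiCl in THF at −78 °C (internal quench) to give 7-methoxy-5-(methoxymethoxy)-3-(3-methylbut-2-en-1-yl)-2-[(trimethylsilyl)ethynyl]-4H-chromen-4-one F1. F1 and 15 are then combined with catalytic Bu4N+ Ph3SiF2− in THF at −20 °C, which should deliver the silyl ether 3-methoxy-4-{[7-methoxy-5-(methoxymethoxy)-3-(3-methylbut-2-en-1-yl)-4-oxo-4H-chromen-2-yl]ethynyl}-4-(trimethylsilyloxy)cyclobut-2-en-1-one F2. Dilute aqueous citric acid at 0 °C frees the carbinol 17.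

Step 11 is next. The cis-chromonyl group has to turn inward during the disrotatory closure; if this slows the electrocyclisation, the ketene may be lost to dimerisation or to attack by the neighbouring enol hydroxyl, and the hydroquinone may oxidise in air. The fallback sets out from 17 and returns at 21, and runs the ring expansion at the alkyne level, whose linear terminus has no inside substituent. Alkyne 17 is thermolysed in degassed p-xylene at 138 °C; the enynyl ketene closes through the 1,4-diradical and hydroxyl-hydrogen transfer to the air-stable quinone 2-methoxy-5-[7-methoxy-5-(methoxymethoxy)-3-(3-methylbut-2-en-1-yl)-4-oxo-4H-chromen-2-yl]cyclohexa-2,5-diene-1,4-dione F3. Some five-membered closure has to be accepted on this path. F3 is purified and reduced with aqueous Na2S2O4 in EtOAc–water to 21.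

Step 10 is third. The newly formed chromone-conjugated alkene or the strained enone may be over-reduced, or the catalyst may stall. The fallback sets out from 17 and returns at 21, and replaces the cis semi-hydrogenation by a two-stage trans reduction. Ruthenium-catalysed trans-hydrosilylation ([Cp*Ru(MeCN)3]PF6 cat., (EtO)3SiH, CH2Cl2, 0 °C) should give the vinylsilane 4-hydroxy-3-methoxy-4-{(Z)-2-[7-methoxy-5-(methoxymethoxy)-3-(3-methylbut-2-en-1-yl)-4-oxo-4H-chromen-2-yl]-2-(triethoxysilyl)ethenyl}cyclobut-2-en-1-one F4. Protodesilylation (CuI, Bu4NF, THF, 0 °C) then gives the (E)-alkene 4-hydroxy-3-methoxy-4-{(E)-2-[7-methoxy-5-(methoxymethoxy)-3-(3-methylbut-2-en-1-yl)-4-oxo-4H-chromen-2-yl]ethenyl}cyclobut-2-en-1-one F5. Heating F5 in degassed toluene at 110 °C, as in step 11, gives 21, with the chromone on the outside of the cyclising triene.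

**Further compounds**
F1 | step 9 | 7-methoxy-5-(methoxymethoxy)-3-(3-methylbut-2-en-1-yl)-2-[(trimethylsilyl)ethynyl]-4H-chromen-4-one | C[Si](C)(C)C#Cc1oc2cc(OC)cc(OCOC)c2c(=O)c1CC=C(C)C
F2 | step 9 | 3-methoxy-4-{[7-methoxy-5-(methoxymethoxy)-3-(3-methylbut-2-en-1-yl)-4-oxo-4H-chromen-2-yl]ethynyl}-4-(trimethylsilyloxy)cyclobut-2-en-1-one (racemic) | COC1=CC(=O)C1(O[Si](C)(C)C)C#Cc1oc2cc(OC)cc(OCOC)c2c(=O)c1CC=C(C)C
F3 | step 11 | 2-methoxy-5-[7-methoxy-5-(methoxymethoxy)-3-(3-methylbut-2-en-1-yl)-4-oxo-4H-chromen-2-yl]cyclohexa-2,5-diene-1,4-dione | COC1=CC(=O)C(c2oc3cc(OC)cc(OCOC)c3c(=O)c2CC=C(C)C)=CC1=O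
F4 | step 10 | 4-hydroxy-3-methoxy-4-{(Z)-2-[7-methoxy-5-(methoxymethoxy)-3-(3-methylbut-2-en-1-yl)-4-oxo-4H-chromen-2-yl]-2-(triethoxysilyl)ethenyl}cyclobut-2-en-1-one (racemic) | COC1=CC(=O)C1(O)/C=C(\[Si](OCC)(OCC)OCC)c1oc2cc(OC)cc(OCOC)c2c(=O)c1CC=C(C)C
F5 | step 10 | 4-hydroxy-3-methoxy-4-{(E)-2-[7-methoxy-5-(methoxymethoxy)-3-(3-methylbut-2-en-1-yl)-4-oxo-4H-chromen-2-yl]ethenyl}cyclobut-2-en-1-one (racemic) | COC1=CC(=O)C1(O)/C=C/c1oc2cc(OC)cc(OCOC)c2c(=O)c1CC=C(C)C
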